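## Structural features

Xestin A (17) is a 3,6-dihydro-1,2-dioxine, a six-membered cyclic peroxide O1–O2–C3–C4=C5–C6 whose C4=C5 bond is cis by ring constraint; in the backbone numbering used throughout, C1 is the ester carbonyl, C2 the methylene and C3 to C6 the ring carbons, with O2 on C3 and O1 on C6. C6 is a fully substituted peroxyketal carbon (O1, OMe, C5 and an unbranched C18 chain), whereas C3 is a secondary peroxide carbon (O2, H, C4 and CH2CO2Me), so the ester carbonyl C1 stands 1,3 to the peroxide oxygen on C3. The two stereocentres (3R,6R) face each other 1,4 across the ring with OMe and the acetate arm cis, and the only other stereo-element is the (14E,16E)-diene at the chain end, thirteen methylenes away from C6. The fragile groups are the O–O bond (phosphines, hydrides, low-valent metals, hydrogenation), the C3–H bond that is allylic and α to the peroxide (base-induced Kornblum–DeLaMare fragmentation), the β-peroxy ester (E1cB elimination), the acid-labile C6 ketal and the chain diene, which reacts with singlet oxygen, electrophiles and metathesis catalysts. The real difficulty is to make the C3–O–O bond with absolute control, because C3 cannot be corrected later, and to do so with an oxygen source that ignores the chain diene. C6 is an anomeric centre: in the half-chair the cis isomer can hold OMe pseudo-axial (anomeric stabilisation by O1) with both carbon substituents pseudo-equatorial, so C6 can be left to equilibration. The key step exploits two features, namely that C3 is the β-carbon of the C1 carbonyl, so that O2–C3 is a retro-conjugate-addition bond, and that C3–C4=C5–C6, oxygenated at both ends with a cis alkene, is the pattern of a ring-opened 2-substituted furan.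

## Logic of the disconnections

17 ⇒ 16. The ring bond O1–C6 is cut and C6 is written as a dimethyl ketal, with the peroxide on C3 carrying a ketal-type cap. C6 is the acid-labile anomeric carbon, so this is the one ring bond that can be made reversibly. The ring and the C6 stereocentre leave the problem and only C3 remains. The forward step needs acid mild enough for the O–O bond, a cis C4=C5 bond, and an equilibrium at C6 that favours the cis isomer.

16 ⇒ 15 ⇒ 14. No skeletal bond is cut; C1 goes back from ester to acid to aldehyde. Only the aldehyde allows iminium activation of C2=C3. Nothing is gained in size; the step places the activating group. The forward oxidation and methylation must be non-basic and non-reducing.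

14 ⇒ 11 + 13 (key). The O2–C3 bond is cut in the retro-conjugate-addition sense. C3 is β to C1 and is the only stereocentre that cannot be equilibrated. A catalyst-controlled addition of an O–O nucleophile installs the peroxide and its configuration together, by ground-state chemistry that leaves the chain diene alone. The gain is that a chiral peroxide falls to an achiral dienal and a four-carbon hydroperoxide. The forward step must attack C3 and not the vinylogous C5, give peroxide and not epoxide, control the face, and keep C4=C5 cis. In one sentence, the route is the catalyst-controlled conjugate addition of 13 to C3 of 11.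

13 ⇒ 12. The C=C bond of 12 is cleaved; the O–O unit comes from ozone trapped by methanol. The forward step must avoid any reductive work-up.

11 ⇒ 10 ⇒ 9. Functional-group level only: aldehyde from Weinreb amide, ketal from ketone. The ketal hides the cis-enone from the amine catalyst, which would isomerise it, and pre-installs the C6 methoxy group. The forward ketalisation must not isomerise C4=C5.

9 ⇒ 8 ⇒ 7. The C2=C3 bond is cut (olefination of the C3 aldehyde). The two carbonyl carbons C3 and C6 are then joined through one oxygen into the aromatic five-membered ring of 7. All of C3–C6, the C6 carbonyl and the cis geometry come from a flat heteroarene. The ring-opening oxidant must select the heteroarene over the chain diene.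

7 ⇒ 4 + 5 (via 6). The C(sp3)–C(sp3) bond between side-chain C12 and C13 is cut, so the (E,E)-diene is bought ready-made in 5. The forward coupling must substitute at the acetate-bearing carbon without allylic transposition.

4 ⇒ 1 + 2 (via 3). The bond between the heteroaryl C2 and the chain is cut, giving two commodity chemicals. The forward step must mono-alkylate a dibromide.

## Other disconnections considered

Alternative 1: The first idea is to cut O2–C3 and O1–C6 together: [4+2] cycloaddition of singlet oxygen to the 1-methoxy-1,3-diene A1, methyl (3E,5E,20E,22E)-6-methoxytetracosa-3,5,20,22-tetraenoate. It would close the ring and set the cis relationship in one suprafacial step. The chosen plan is preferred on three grounds. Nothing controls which diene face is attacked, so 17 could only form as a racemate. The enol-ether end of A1 invites [2+2] and ene pathways. The chain (E,E)-diene is itself a singlet-oxygen diene, so it would have to be built after the peroxide, on a base- and phosphine-sensitive molecule.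

Alternative 2: Cut C4=C5: ring-closing metathesis of the bis-allylic mixed peroxide A2, methyl (3R)-3-{[(17E,19E)-3-methoxyhenicosa-1,17,19-trien-3-yl]peroxy}pent-4-enoate, with the second-generation Grubbs catalyst. The ring alkene would be cis by construction. The step creates no stereocentre, and A2 still needs an enantiopure secondary allylic hydroperoxide, so the C3 problem is only moved. The vinyl group on the fully substituted C6 is a slow partner, and the chain diene would compete for the carbene.

Alternative 3: Cut the C3–CH2 bond: ionise the furan-derived bis-acetal A3, 6-methoxy-6-[(14E,16E)-octadeca-14,16-dien-1-yl]-3,6-dihydro-1,2-dioxin-3-yl acetate, to the cyclic peroxycarbenium ion at C3 and add a silyl ketene acetal of methyl acetate. This would be very short. The cation is planar and A3 is racemic at a labile C6, so C3 would be set only by 1,4-induction and 17 would be racemic at best. The C6 ketal would also compete in the ionisation, and the allyl-type cation could be attacked at C5. The chosen plan keeps the furan idea but lets a catalyst decide C3.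

Key step: step 7

Remark on the chemistry: C6 of 17 is a peroxyketal centre that epimerises under acid, so it is set last under equilibrating conditions. The facial sense in step 7 is assigned from the steric model of the diarylprolinol silyl ether iminium ion; the enantiomeric catalyst would invert it.

## Route

Step 1
Reactants: 1 furan; 2 1,12-dibromododecane
Product: 4 2-(12-bromododecyl)furan, via furan-2-yllithium 3 (not isolated)
Conditions: n-BuLi, THF, 0 °C; then 2 (3 equiv), DMPU, −78 °C → rt
Reagents that add atoms: none
Why: α-Lithiation of furan followed by SN2 alkylation with a primary bromide; the threefold excess of 2 suppresses double alkylation and no stereocentre is involved.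

Step 2
Reactants: 4 2-(12-bromododecyl)furan; 5 (2E,4E)-hexa-2,4-dien-1-yl acetate
Product: 7 2-[(14E,16E)-octadeca-14,16-dien-1-yl]furan, via [12-(furan-2-yl)dodecyl]magnesium bromide 6 (not isolated)
Conditions: Mg, THF, 40 °C; then 5, Li2CuCl4 (3 mol%), THF, −20 → 0 °C
Reagents that add atoms: none
Why: Grignard formation and copper-catalysed cross-coupling with a dienylic acetate; substitution at the acetate-bearing carbon should be favoured at low temperature and leaves the (E,E)-diene of 5 untouched, and the cuprate path should outrun addition to the acetate carbonyl.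

Step 3
Reactants: 7 2-[(14E,16E)-octadeca-14,16-dien-1-yl]furan
Product: 9 (2E,4Z,20E,22E)-N-methoxy-N-methyl-6-oxotetracosa-2,4,20,22-tetraenamide, via (2Z,18E,20E)-4-oxodocosa-2,18,20-trienal 8 (not isolated)
Conditions: NBS, NaHCO3, acetone/H2O (10:1), −20 °C; cold extraction; then Ph3P=CHC(O)N(OMe)Me, CH2Cl2, 0 °C → rt
Reagents that add atoms: water, O; N-methoxy-N-methyl-2-(triphenyl-λ5-phosphanylidene)acetamide, CON(C)C(=O)C=P(c1ccccc1)(c1ccccc1)c1ccccc1
Why: Oxidative dearomatisation of the 2-alkylfuran (bromination at C5, hydration, ring opening) gives the cis-ene-1,4-dicarbonyl unit, whose cis bond is inherited from the ring; the electron-rich furan should consume NBS far faster than the unactivated diene. The stabilised ylide then olefinates only the aldehyde (Wittig reaction, E-selective), which fixes C2=C3 as E and leaves C4=C5 as Z.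

Step 4
Reactants: 9 (2E,4Z,20E,22E)-N-methoxy-N-methyl-6-oxotetracosa-2,4,20,22-tetraenamide
Product: 10 (2E,4Z,20E,22E)-N,6,6-trimethoxy-N-methyltetracosa-2,4,20,22-tetraenamide
Conditions: MeOSiMe3 (3 equiv), Me3SiOTf (5 mol%), CH2Cl2, −78 °C; pyridine quench
Reagents that add atoms: methoxytrimethylsilane, CO[Si](C)(C)C
Why: Noyori ketalisation: silyl triflate-catalysed exchange with the silyl methyl ether at −78 °C converts conjugated ketones into dimethyl ketals without equilibrating the double bonds. The ketal removes the enone that the amine of step 7 would isomerise and pre-installs the C6 methoxy group.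

Step 5
Reactants: 10 (2E,4Z,20E,22E)-N,6,6-trimethoxy-N-methyltetracosa-2,4,20,22-tetraenamide
Product: 11 (2E,4Z,20E,22E)-6,6-dimethoxytetracosa-2,4,20,22-tetraenal
Conditions: i-Bu2AlH, THF, −78 °C; aq. KNaC4H4O6 (Rochelle salt)
Reagents that add atoms: none
Why: Hydride reduction of a Weinreb amide stops at the aldehyde because the chelated tetrahedral aluminate survives until work-up; the ketal and the alkenes are inert to i-Bu2AlH at −78 °C, and the non-acidic work-up protects the allylic ketal.

Step 6
Reactants: 12 2,3-dimethylbut-2-ene
Product: 13 2-hydroperoxy-2-methoxypropane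
Conditions: O3, CH2Cl2/MeOH (1:1), −78 °C; N2 purge, no reductive work-up
Reagents that add atoms: ozone, [O-][O+]=O; methanol, CO
Why: Ozonolysis of a tetrasubstituted alkene in methanol: Criegee cleavage gives acetone and its carbonyl oxide, which methanol traps as the α-methoxy hydroperoxide.

Step 7
Reactants: 11 (2E,4Z,20E,22E)-6,6-dimethoxytetracosa-2,4,20,22-tetraenal; 13 2-hydroperoxy-2-methoxypropane
Product: 14 (3R,4Z,20E,22E)-6,6-dimethoxy-3-[(2-methoxypropan-2-yl)peroxy]tetracosa-4,20,22-trienal
Conditions: (R)-2-[diphenyl(trimethylsilyloxy)methyl]pyrrolidine (20 mol%), PhCO2H (20 mol%), 13 (2 equiv), toluene, 0 °C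
Reagents that add atoms: none
Why: Iminium-catalysed enantioselective conjugate addition of a hydroperoxide to an α,β-unsaturated aldehyde (β-peroxidation); the closest known type is the amine-catalysed peroxidation and epoxidation of enals with hydroperoxides. The amine condenses with 11 to the (E)-configured s-trans iminium ion, 13 adds through its terminal oxygen to C3 with benzoate as general base, and the enamine is protonated at C2 and hydrolysed to release 14 and the catalyst. The step closes no ring: it forms only the O2–C3 bond, and the six-membered ring is closed in step 10 by 6-exo capture of the C6 oxocarbenium ion. C3 is controlled by the catalyst alone: the diphenyl(trimethylsilyloxy)methyl group blocks one face of the iminium π system, so the (R)-catalyst should deliver oxygen to the open face, which gives (3R) (priorities O > C4 > C2 > H). Attack at C3 over the vinylogous C5 terminus is secured by the fully substituted C6 ketal attached to C5; the ketal also removes the enone that an amine would isomerise, which protects the cis C4=C5 bond. Protonation of the enamine must beat its collapse onto the O–O bond, which the acid co-catalyst, the low temperature and the hindered tertiary peroxide are meant to ensure. The remote diene and both ketals should be inert to these near-neutral conditions, and crude 14 is carried on without chromatography because a β-peroxy aldehyde can eliminate on silica.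

Step 8
Reactants: 14 (3R,4Z,20E,22E)-6,6-dimethoxy-3-[(2-methoxypropan-2-yl)peroxy]tetracosa-4,20,22-trienal
Product: 15 (3R,4Z,20E,22E)-6,6-dimethoxy-3-[(2-methoxypropan-2-yl)peroxy]tetracosa-4,20,22-trienoic acid
Conditions: NaClO2, NaH2PO4, 2-methylbut-2-ene, t-BuOH/H2O, 0 °C
Reagents that add atoms: sodium chlorite, [Na+].[O-]Cl=O
Why: Pinnick oxidation converts aldehydes into acids without touching peroxides or alkenes, the hypochlorite being scavenged by 2-methylbut-2-ene; short contact at 0 °C in phosphate buffer is meant to keep both ketals intact, and the C3 stereocentre is not α to the carbonyl and cannot epimerise.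

Step 9
Reactants: 15 (3R,4Z,20E,22E)-6,6-dimethoxy-3-[(2-methoxypropan-2-yl)peroxy]tetracosa-4,20,22-trienoic acid
Product: 16 methyl (3R,4Z,20E,22E)-6,6-dimethoxy-3-[(2-methoxypropan-2-yl)peroxy]tetracosa-4,20,22-trienoate
Conditions: Me3SiCHN2, toluene/MeOH (4:1), 0 °C
Reagents that add atoms: (trimethylsilyl)diazomethane, C[Si](C)(C)C=[N+]=[N-]
Why: Methylation of the acid by diazomethane generated from Me3SiCHN2 and methanol; the conditions are neutral, so neither the ketals nor the β-peroxy ester (E1cB) are endangered, and the acid is esterified at once so that it cannot cleave its own ketals.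

Step 10
Reactants: 16 methyl (3R,4Z,20E,22E)-6,6-dimethoxy-3-[(2-methoxypropan-2-yl)peroxy]tetracosa-4,20,22-trienoate
Product: 17 methyl 2-[(3R,6R)-6-methoxy-6-[(14E,16E)-octadeca-14,16-dien-1-yl]-3,6-dihydro-1,2-dioxin-3-yl]acetate (xestin A)
Conditions: CSA (10 mol%), CH2Cl2, 0 °C → rt; solid NaHCO3 quench
Reagents that add atoms: none
Why: Acid-catalysed intramolecular peroxyketal exchange: CSA ionises the C6 dimethyl ketal to an oxocarbenium ion, which is captured 6-exo by the peroxide oxygen bound to the acetone-derived carbon, whose 2-methoxypropan-2-yl group leaves as 2,2-dimethoxypropane; only the cis C4=C5 geometry allows closure. C6 is set under equilibrating conditions: reversible ionisation should funnel both C6 epimers toward (6R), in which OMe is pseudo-axial (anomeric effect) and both carbon substituents are pseudo-equatorial, with OMe cis to the C3 arm. C3 is untouched.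

## Compound list

1 | furan | c1ccoc1 | starting material
2 | 1,12-dibromododecane | BrCCCCCCCCCCCCBr | starting material
3 | furan-2-yllithium | [Li]c1ccco1 | intermediate
4 | 2-(12-bromododecyl)furan | BrCCCCCCCCCCCCc1ccco1 | intermediate
5 | (2E,4E)-hexa-2,4-dien-1-yl acetate | CC(=O)OC/C=C/C=C/C | starting material
6 | [12-(furan-2-yl)dodecyl]magnesium bromide | Br[Mg]CCCCCCCCCCCCc1ccco1 | intermediate
7 | 2-[(14E,16E)-octadeca-14,16-dien-1-yl]furan | C/C=C/C=C/CCCCCCCCCCCCCc1ccco1 | intermediate
8 | (2Z,18E,20E)-4-oxodocosa-2,18,20-trienal | O=C/C=C\C(=O)CCCCCCCCCCCCC/C=C/C=C/C | intermediate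
9 | (2E,4Z,20E,22E)-N-methoxy-N-methyl-6-oxotetracosa-2,4,20,22-tetraenamide | CON(C)C(=O)/C=C/C=C\C(=O)CCCCCCCCCCCCC/C=C/C=C/C | intermediate
10 | (2E,4Z,20E,22E)-N,6,6-trimethoxy-N-methyltetracosa-2,4,20,22-tetraenamide | CON(C)C(=O)/C=C/C=C\C(OC)(OC)CCCCCCCCCCCCC/C=C/C=C/C | intermediate
11 | (2E,4Z,20E,22E)-6,6-dimethoxytetracosa-2,4,20,22-tetraenal | O=C/C=C/C=C\C(OC)(OC)CCCCCCCCCCCCC/C=C/C=C/C | intermediate
12 | 2,3-dimethylbut-2-ene | CC(C)=C(C)C | starting material
13 | 2-hydroperoxy-2-methoxypropane | COC(C)(C)OO | intermediate
14 | (3R,4Z,20E,22E)-6,6-dimethoxy-3-[(2-methoxypropan-2-yl)peroxy]tetracosa-4,20,22-trienal | O=CC[C@@H](OOC(C)(C)OC)/C=C\C(OC)(OC)CCCCCCCCCCCCC/C=C/C=C/C | intermediate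
15 | (3R,4Z,20E,22E)-6,6-dimethoxy-3-[(2-methoxypropan-2-yl)peroxy]tetracosa-4,20,22-trienoic acid | OC(=O)C[C@@H](OOC(C)(C)OC)/C=C\C(OC)(OC)CCCCCCCCCCCCC/C=C/C=C/C | intermediate
16 | methyl (3R,4Z,20E,22E)-6,6-dimethoxy-3-[(2-methoxypropan-2-yl)peroxy]tetracosa-4,20,22-trienoate | COC(=O)C[C@@H](OOC(C)(C)OC)/C=C\C(OC)(OC)CCCCCCCCCCCCC/C=C/C=C/C | intermediate
17 | methyl 2-[(3R,6R)-6-methoxy-6-[(14E,16E)-octadeca-14,16-dien-1-yl]-3,6-dihydro-1,2-dioxin-3-yl]acetate (xestin A) | C/C=C/C=C/CCCCCCCCCCCCC[C@]1(OC)C=C[C@@H](CC(=O)OC)OO1 | target

## Step count and least certain steps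

Total: 10 steps. Longest linear sequence: 9 steps (steps 1–5 and 7–10); step 6 is a one-step branch that makes the hydroperoxide.

**Step 7 (key step).** The most likely failure is collapse of the β-peroxy enamine onto the O–O bond, which gives oxirane closure and loss of the peroxide before C2 is protonated. This is inherent to amine catalysis of peroxide additions to enals. Lesser risks are attack at the vinylogous C5 terminus, loss of the cis C4=C5 geometry in the extended iminium ion, and poor facial selectivity. The fallback avoids any enamine, sets out from 8 and returns at 17. Wittig olefination of 8 with Ph3P=CHCO2Me would give methyl (2E,4Z,20E,22E)-6-oxotetracosa-2,4,20,22-tetraenoate F1 as the keto dienoate. Acid-catalysed exchange of F1 with urea–H2O2 and MeOH/HC(OMe)3 would give methyl (2E,4Z,20E,22E)-6-hydroperoxy-6-methoxytetracosa-2,4,20,22-tetraenoate F2 as the racemic methoxy hydroperoxy ketal. Amine-mediated 6-exo conjugate addition of the hydroperoxide of F2 to its enoate (Et2NH, CF3CH2OH), then CSA equilibration at C6, would give 17 together with its enantiomer, methyl 2-[(3S,6S)-6-methoxy-6-[(14E,16E)-octadeca-14,16-dien-1-yl]-3,6-dihydro-1,2-dioxin-3-yl]acetate F3 as the other half of the racemate. A kinetic resolution by enantioselective Kornblum–DeLaMare fragmentation would follow, with the cinchona alkaloid base (quinidine or quinine series) chosen to remove the C3–H of F3 preferentially. It would convert F3 into methyl (4Z,20E,22E)-3,6-dioxotetracosa-4,20,22-trienoate F4 with loss of methanol and leave 17 untouched, and the ring-opened ene-dione F4 should be separable from 17 by chromatography.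

**Step 4.** The most likely failure is loss of the cis C4=C5 geometry by bond rotation in the silylated dienyl oxocarbenium ion, together with slow ketalisation of an electron-poor cross-conjugated ketone. The fallback masks C6 at the alcohol level instead, sets out from 9 and returns at 17. Luche reduction of 9 (NaBH4, CeCl3·7H2O, MeOH, −78 °C) would give (2E,4Z,20E,22E)-6-hydroxy-N-methoxy-N-methyltetracosa-2,4,20,22-tetraenamide F5 as the racemic C6 carbinol. Silylation of F5 with t-BuMe2SiCl and imidazole would give (2E,4Z,20E,22E)-6-[(tert-butyldimethylsilyl)oxy]-N-methoxy-N-methyltetracosa-2,4,20,22-tetraenamide F6 as the silyl ether, and i-Bu2AlH would reduce F6 to (2E,4Z,20E,22E)-6-[(tert-butyldimethylsilyl)oxy]tetracosa-2,4,20,22-tetraenal F7 as the silyloxy dienal. The conditions of step 7 applied to F7 would give (3R,4Z,20E,22E)-6-[(tert-butyldimethylsilyl)oxy]-3-[(2-methoxypropan-2-yl)peroxy]tetracosa-4,20,22-trienal F8 as a pair of C6 epimers. The conditions of step 8 would oxidise F8 to (3R,4Z,20E,22E)-6-[(tert-butyldimethylsilyl)oxy]-3-[(2-methoxypropan-2-yl)peroxy]tetracosa-4,20,22-trienoic acid F9 and those of step 9 would convert F9 into methyl (3R,4Z,20E,22E)-6-[(tert-butyldimethylsilyl)oxy]-3-[(2-methoxypropan-2-yl)peroxy]tetracosa-4,20,22-trienoate F10 as the methyl ester. HF·pyridine would remove the silyl group of F10 and free methyl (3R,4Z,20E,22E)-6-hydroxy-3-[(2-methoxypropan-2-yl)peroxy]tetracosa-4,20,22-trienoate F11 as the C6 alcohol, and Dess–Martin periodinane would oxidise F11 to methyl (3R,4Z,20E,22E)-3-[(2-methoxypropan-2-yl)peroxy]-6-oxotetracosa-4,20,22-trienoate F12 as the cis-enone. CSA in CH2Cl2/MeOH would then transfer the peroxide of F12 onto the ketone with loss of acetone and give 17.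

**Step 3.** The most likely failure is competing bromination or bromohydrin formation at the chain diene, and cis-to-trans isomerisation of the ene-dicarbonyl unit before the Wittig reaction. The fallback oxidises the heteroarene before the diene is present, sets out from 4 and returns at 8. NBS and NaHCO3 in MeOH at −30 °C would convert 4 into 2-(12-bromododecyl)-2,5-dimethoxy-2,5-dihydrofuran F13 as a mixture of diastereomeric cyclic bis-acetals. Magnesium would turn F13 into [12-(2,5-dimethoxy-2,5-dihydrofuran-2-yl)dodecyl]magnesium bromide F14 as its Grignard reagent, and coupling of F14 with 5 under Li2CuCl4 catalysis would give 2,5-dimethoxy-2-[(14E,16E)-octadeca-14,16-dien-1-yl]-2,5-dihydrofuran F15 as the diene-bearing bis-acetal. Brief hydrolysis of F15 (aq. AcOH, acetone, 0 °C) would release 8 just before the Wittig half of step 3.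

**Step 10.** The most likely failure is an insufficient thermodynamic bias at C6, so that both C6 epimers persist, or slow exchange of the two ketals. The fallback replaces equilibration by kinetic trapping, sets out from 16 and returns at 17. Aqueous AcOH/THF would hydrolyse both ketals of 16, and the liberated cis-hydroperoxy enone would close to methyl 2-[(3R)-6-hydroxy-6-[(14E,16E)-octadeca-14,16-dien-1-yl]-3,6-dihydro-1,2-dioxin-3-yl]acetate F16 as the cyclic peroxy-hemiketal, a mixture of C6 epimers. Low-temperature methylation of F16 through the cyclic peroxycarbenium ion (MeOSiMe3, Me3SiOTf cat., CH2Cl2, −78 °C) should deliver methoxide along the pseudo-axial trajectory and give 17 under stereoelectronic control. The same detour would absorb any ketal lost in step 8.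

## Further compounds

F1 | step 7 | methyl (2E,4Z,20E,22E)-6-oxotetracosa-2,4,20,22-tetraenoate | COC(=O)/C=C/C=C\C(=O)CCCCCCCCCCCCC/C=C/C=C/C
F2 | step 7 | methyl (2E,4Z,20E,22E)-6-hydroperoxy-6-methoxytetracosa-2,4,20,22-tetraenoate | COC(=O)/C=C/C=C\C(OC)(OO)CCCCCCCCCCCCC/C=C/C=C/C
F3 | step 7 | methyl 2-[(3S,6S)-6-methoxy-6-[(14E,16E)-octadeca-14,16-dien-1-yl]-3,6-dihydro-1,2-dioxin-3-yl]acetate | C/C=C/C=C/CCCCCCCCCCCCC[C@@]1(OC)C=C[C@H](CC(=O)OC)OO1
F4 | step 7 | methyl (4Z,20E,22E)-3,6-dioxotetracosa-4,20,22-trienoate | COC(=O)CC(=O)/C=C\C(=O)CCCCCCCCCCCCC/C=C/C=C/C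
F5 | step 4 | (2E,4Z,20E,22E)-6-hydroxy-N-methoxy-N-methyltetracosa-2,4,20,22-tetraenamide | CON(C)C(=O)/C=C/C=C\C(O)CCCCCCCCCCCCC/C=C/C=C/C
F6 | step 4 | (2E,4Z,20E,22E)-6-[(tert-butyldimethylsilyl)oxy]-N-methoxy-N-methyltetracosa-2,4,20,22-tetraenamide | CON(C)C(=O)/C=C/C=C\C(O[Si](C)(C)C(C)(C)C)CCCCCCCCCCCCC/C=C/C=C/C
F7 | step 4 | (2E,4Z,20E,22E)-6-[(tert-butyldimethylsilyl)oxy]tetracosa-2,4,20,22-tetraenal | O=C/C=C/C=C\C(O[Si](C)(C)C(C)(C)C)CCCCCCCCCCCCC/C=C/C=C/C
F8 | step 4 | (3R,4Z,20E,22E)-6-[(tert-butyldimethylsilyl)oxy]-3-[(2-methoxypropan-2-yl)peroxy]tetracosa-4,20,22-trienal | O=CC[C@@H](OOC(C)(C)OC)/C=C\C(O[Si](C)(C)C(C)(C)C)CCCCCCCCCCCCC/C=C/C=C/C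
F9 | step 4 | (3R,4Z,20E,22E)-6-[(tert-butyldimethylsilyl)oxy]-3-[(2-methoxypropan-2-yl)peroxy]tetracosa-4,20,22-trienoic acid | OC(=O)C[C@@H](OOC(C)(C)OC)/C=C\C(O[Si](C)(C)C(C)(C)C)CCCCCCCCCCCCC/C=C/C=C/C
F10 | step 4 | methyl (3R,4Z,20E,22E)-6-[(tert-butyldimethylsilyl)oxy]-3-[(2-methoxypropan-2-yl)peroxy]tetracosa-4,20,22-trienoate | COC(=O)C[C@@H](OOC(C)(C)OC)/C=C\C(O[Si](C)(C)C(C)(C)C)CCCCCCCCCCCCC/C=C/C=C/C
F11 | step 4 | methyl (3R,4Z,20E,22E)-6-hydroxy-3-[(2-methoxypropan-2-yl)peroxy]tetracosa-4,20,22-trienoate | COC(=O)C[C@@H](OOC(C)(C)OC)/C=C\C(O)CCCCCCCCCCCCC/C=C/C=C/C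
F12 | step 4 | methyl (3R,4Z,20E,22E)-3-[(2-methoxypropan-2-yl)peroxy]-6-oxotetracosa-4,20,22-trienoate | COC(=O)C[C@@H](OOC(C)(C)OC)/C=C\C(=O)CCCCCCCCCCCCC/C=C/C=C/C
F13 | step 3 | 2-(12-bromododecyl)-2,5-dimethoxy-2,5-dihydrofuran | COC1C=CC(CCCCCCCCCCCCBr)(OC)O1
F14 | step 3 | [12-(2,5-dimethoxy-2,5-dihydrofuran-2-yl)dodecyl]magnesium bromide | COC1C=CC(CCCCCCCCCCCC[Mg]Br)(OC)O1
F15 | step 3 | 2,5-dimethoxy-2-[(14E,16E)-octadeca-14,16-dien-1-yl]-2,5-dihydrofuran | COC1C=CC(CCCCCCCCCCCCC/C=C/C=C/C)(OC)O1
F16 | step 10 | methyl 2-[(3R)-6-hydroxy-6-[(14E,16E)-octadeca-14,16-dien-1-yl]-3,6-dihydro-1,2-dioxin-3-yl]acetate | C/C=C/C=C/CCCCCCCCCCCCCC1(O)C=C[C@@H](CC(=O)OC)OO1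
A1 | alternative 1 | methyl (3E,5E,20E,22E)-6-methoxytetracosa-3,5,20,22-tetraenoate | COC(=O)C/C=C/C=C(/OC)CCCCCCCCCCCCC/C=C/C=C/C
A2 | alternative 2 | methyl (3R)-3-{[(17E,19E)-3-methoxyhenicosa-1,17,19-trien-3-yl]peroxy}pent-4-enoate | COC(=O)C[C@H](C=C)OOC(OC)(C=C)CCCCCCCCCCCCC/C=C/C=C/C
A3 | alternative 3 | 6-methoxy-6-[(14E,16E)-octadeca-14,16-dien-1-yl]-3,6-dihydro-1,2-dioxin-3-yl acetate | CC(=O)OC1C=CC(OC)(CCCCCCCCCCCCC/C=C/C=C/C)OO1
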